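**Plan**

- The target is 2,5,6-tribromo-1-methylgramine N-oxide. Retrosynthesis cuts the N–O bond first, then the side-chain C–N bond (back through the alcohol to a C3 ester), then C2–Br to C–H and C5–Br/C6–Br to C–Si.
- Ring A (the benzo ring) has hydrogen at C4 and C7 and its only substituents, the two bromines, on the adjacent carbons C5 and C6. These two carbons therefore map onto a symmetrical alkyne with ipso-replaceable silyl groups, and ring A is cut at C4–C5 and C6–C7 to a pyrrole-fused 2-pyranone that gives up CO2.
- The pyranone is opened at its lactone to a 2-formylpyrrole-3-acetic acid; the pyrrole comes from tosylmethyl isocyanide and dimethyl glutaconate.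
- Forward order of rings: pyrrole, then pyranone, then ring A by Diels–Alder addition and loss of CO2. The C2 bromine, the C5/C6 bromines, the amine arm and the N-oxide follow.
- Stereochemistry: the target has no stereocentre. The sp3 centres of the two transient intermediates are racemic and vanish on aromatisation.

Key step: step 6

Assumption: the C7-unsubstituted pyranopyrrolone made in step 5 is treated as an isolable solid, like its C7-alkyl relatives, and is used promptly.

**Route**

Step 1
Reactants: 1 tosylmethyl isocyanide; 2 dimethyl (E)-glutaconate
Product: 3 methyl 4-(2-methoxy-2-oxoethyl)-1H-pyrrole-3-carboxylate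
Conditions: NaH, DMSO/Et2O, 0 °C → rt
Reagents that add atoms: none
Why: Van Leusen pyrrole synthesis: the TosMIC anion adds to the enoate carbon β to the conjugated ester, the ester enolate closes onto the isocyanide carbon, and loss of sulfinate followed by tautomerisation leaves the 3,4-disubstituted pyrrole with the ester on C3 and the acetate arm on C4.

Step 2
Reactants: 3 methyl 4-(2-methoxy-2-oxoethyl)-1H-pyrrole-3-carboxylate
Product: 4 methyl 4-(2-methoxy-2-oxoethyl)-1-methylpyrrole-3-carboxylate
Conditions: Cs2CO3, MeI (1.1 equiv), DMF, rt
Reagents that add atoms: iodomethane, CI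
Why: N-Alkylation of the pyrrolide anion: the ester-acidified N–H is removed by carbonate, which is too weak to enolise the acetate arm, so methylation stays on nitrogen.

Step 3
Reactants: 4 methyl 4-(2-methoxy-2-oxoethyl)-1-methylpyrrole-3-carboxylate
Product: 6 methyl 5-formyl-4-(2-methoxy-2-oxoethyl)-1-methylpyrrole-3-carboxylate, via iminium chloride 5 (not isolated)
Conditions: POCl3, DMF, ClCH2CH2Cl, 0 → 60 °C; then aq NaOAc, 60 °C
Reagents that add atoms: N,N-dimethylformamide, CN(C)C=O; water, O
Why: Vilsmeier–Haack formylation: a pyrrole-3-carboxylate is attacked at the α-carbon remote from the ester, here C5, which the neighbouring alkyl arm activates further, and hydrolysis of the iminium salt releases the aldehyde beside the acetate arm.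

Step 4
Reactants: 6 methyl 5-formyl-4-(2-methoxy-2-oxoethyl)-1-methylpyrrole-3-carboxylate
Product: 7 2-[2-formyl-4-(methoxycarbonyl)-1-methylpyrrol-3-yl]acetic acid
Conditions: LiOH (1.05 equiv), THF/H2O, 0 °C; then aq HCl to pH 3
Reagents that add atoms: lithium hydroxide, [Li+].[OH-]
Why: Chemoselective saponification: the aliphatic ester is far more electrophilic than the pyrrole-3-carboxylate, a vinylogous carbamate, so one equivalent of hydroxide in the cold cleaves only the acetate ester and the non-enolisable aldehyde is untouched.

Step 5
Reactants: 7 2-[2-formyl-4-(methoxycarbonyl)-1-methylpyrrol-3-yl]acetic acid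
Product: 9 methyl 1-methyl-5-oxo-1,5-dihydropyrano[3,4-b]pyrrole-3-carboxylate, via acetoxy lactone 8 (not isolated)
Conditions: Ac2O, 100 °C; evaporate, crystallise from toluene
Reagents that add atoms: none
Why: Cyclodehydration in the manner used to generate 2-benzopyran-3-ones from 2-formylarylacetic acids: the ring-chain lactol tautomer of the aldehyde acid is acetylated and 1,4-elimination of acetic acid across C4 and C7 gives the fused 2-pyranone.

Step 6
Reactants: 9 methyl 1-methyl-5-oxo-1,5-dihydropyrano[3,4-b]pyrrole-3-carboxylate; 10 bis(trimethylsilyl)acetylene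
Product: 12 methyl 1-methyl-5,6-bis(trimethylsilyl)indole-3-carboxylate, via bridged lactone adduct 11 (not isolated)
Conditions: 10 (10 equiv), 1,2-dichlorobenzene, sealed tube, 190 °C
Reagents that add atoms: none
Why: Thermal Diels–Alder addition of the alkyne across the diene termini C4 and C7 of the pyranone (the C4=C3a–C7a=C7 unit) gives the bridged lactone 11, which loses CO2 by retro-Diels–Alder reaction under the same conditions. The closest known reaction types are the alkyne cycloaddition–decarboxylation of pyrano[3,4-b]pyrrol-5(1H)-ones to indoles and the benzannulation of 2-pyranones by bis(trimethylsilyl)acetylene to 1,2-bis(trimethylsilyl)arenes. Ring A, the six-membered carbocycle, closes by an intermolecular [4+2] cycloaddition that forms the C4–C5 and C6–C7 bonds in one event and becomes aromatic through the cycloreversion. No stereocentre reaches the product, because the two bridgehead centres of 11 are flattened when CO2 leaves. The one selectivity needed is addition across the pyranone diene and not across the pyrrole ring; only that mode regains the pyrrole sextet, the pyranone being a masked 1-methylpyrrole-2,3-quinodimethane, and the symmetrical alkyne leaves no orientation to control. The alkyne is a sluggish dienophile, so it is used in large excess at high temperature in a closed vessel.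

Step 7
Reactants: 12 methyl 1-methyl-5,6-bis(trimethylsilyl)indole-3-carboxylate
Product: 14 methyl 2-bromo-1-methyl-5,6-bis(trimethylsilyl)indole-3-carboxylate, via C2-magnesiated ester 13 (not isolated)
Conditions: TMPMgCl·LiCl (1.2 equiv), THF, −20 → 0 °C; then BrCl2CCCl2Br, −20 °C → rt
Reagents that add atoms: 1,2-dibromo-1,1,2,2-tetrachloroethane, BrC(Cl)(Cl)C(Cl)(Cl)Br
Why: Directed deprotonative magnesiation and electrophilic bromination: C2–H is the most acidic C–H (next to nitrogen and ortho to the coordinating ester), the hindered amide base does not add to the ester, and the arylmagnesium takes bromine from the dibromide, which collapses to tetrachloroethene.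

Step 8
Reactants: 14 methyl 2-bromo-1-methyl-5,6-bis(trimethylsilyl)indole-3-carboxylate
Product: 17 methyl 2,5,6-tribromo-1-methylindole-3-carboxylate, via 5-bromo-6-silyl ester 15 (not isolated), via 6-bromo-5-silyl ester 16 (not isolated)
Conditions: Br2 (2.5 equiv), pyridine, CH2Cl2, 0 → 40 °C; aq Na2S2O3 wash
Reagents that add atoms: bromine, BrBr
Why: Electrophilic ipso-bromodesilylation: bromine attacks the silyl-bearing carbons because the Wheland intermediate is stabilised by the β-silicon and loses Me3SiBr instead of a proton, strain between the ortho silyl groups speeds the first exchange, and C2 is already blocked.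

Step 9
Reactants: 17 methyl 2,5,6-tribromo-1-methylindole-3-carboxylate
Product: 18 (2,5,6-tribromo-1-methylindol-3-yl)methanol
Conditions: i-Bu2AlH (2.5 equiv), CH2Cl2, −78 → 0 °C; aq potassium sodium tartrate
Reagents that add atoms: none
Why: Hydride reduction of the ester to the primary alcohol by i-Bu2AlH, which leaves the three C–Br bonds intact and, in the cold, does not hydrogenolyse the indol-3-ylmethanol as LiAlH4 might.

Step 10
Reactants: 18 (2,5,6-tribromo-1-methylindol-3-yl)methanol
Product: 20 1-(2,5,6-tribromo-1-methylindol-3-yl)-N,N-dimethylmethanamine, via mesylate 19 (not isolated)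
Conditions: MsCl, i-Pr2NEt, CH2Cl2, −20 °C; then Me2NH (2 M in THF, excess), −20 °C → rt
Reagents that add atoms: dimethylamine, CNC
Why: Sulfonylation followed by nucleophilic substitution: the indol-3-ylmethyl mesylate ionises readily to a nitrogen-stabilised cation (a vinylogous iminium ion), which excess dimethylamine captures, the excess also suppressing quaternisation of the product.

Step 11
Reactants: 20 1-(2,5,6-tribromo-1-methylindol-3-yl)-N,N-dimethylmethanamine
Product: 21 1-(2,5,6-tribromo-1-methylindol-3-yl)-N,N-dimethylmethanamine N-oxide
Conditions: mCPBA (1.05 equiv), CH2Cl2, 0 °C; filtration through basic Al2O3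
Reagents that add atoms: 3-chloroperoxybenzoic acid, OOC(=O)c1cccc(Cl)c1
Why: Peracid N-oxidation of a tertiary amine: the aliphatic nitrogen lone pair is far more nucleophilic than the electron-poor tribromoindole, and the cold, short reaction avoids Meisenheimer rearrangement of the benzylic-type N-oxide.

**Compound list**

1 | tosylmethyl isocyanide | [C-]#[N+]CS(=O)(=O)c1ccc(C)cc1 | starting material
2 | dimethyl (E)-glutaconate | COC(=O)C/C=C/C(=O)OC | starting material
3 | methyl 4-(2-methoxy-2-oxoethyl)-1H-pyrrole-3-carboxylate | COC(=O)Cc1c[nH]cc1C(=O)OC | intermediate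
4 | methyl 4-(2-methoxy-2-oxoethyl)-1-methylpyrrole-3-carboxylate | COC(=O)Cc1cn(C)cc1C(=O)OC | intermediate
5 | [4-(methoxycarbonyl)-3-(2-methoxy-2-oxoethyl)-1-methylpyrrol-2-yl]methylidene-dimethyliminium chloride (not isolated) | C[N+](C)=Cc1c(CC(=O)OC)c(C(=O)OC)cn1C.[Cl-] | intermediate
6 | methyl 5-formyl-4-(2-methoxy-2-oxoethyl)-1-methylpyrrole-3-carboxylate | Cn1cc(C(=O)OC)c(CC(=O)OC)c1C=O | intermediate
7 | 2-[2-formyl-4-(methoxycarbonyl)-1-methylpyrrol-3-yl]acetic acid | Cn1cc(C(=O)OC)c(CC(=O)O)c1C=O | intermediate
8 | methyl 7-acetoxy-1-methyl-5-oxo-1,4,5,7-tetrahydropyrano[3,4-b]pyrrole-3-carboxylate (racemic, not isolated) | Cn1cc(C(=O)OC)c2CC(=O)OC(OC(C)=O)c12 | intermediate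
9 | methyl 1-methyl-5-oxo-1,5-dihydropyrano[3,4-b]pyrrole-3-carboxylate | CN1C=C(C(=O)OC)C2=CC(=O)OC=C12 | intermediate
10 | bis(trimethylsilyl)acetylene | C[Si](C)(C)C#C[Si](C)(C)C | starting material
11 | bridged lactone adduct: 4,7-dihydroindole core of 12 with an O–C(=O) bridge from C7 (oxygen) to C4 (carbonyl carbon) and a C5=C6 bis(trimethylsilyl)alkene (racemic, not isolated) | Cn1cc(C(=O)OC)c2c1C1OC(=O)C2C([Si](C)(C)C)=C1[Si](C)(C)C | intermediate
12 | methyl 1-methyl-5,6-bis(trimethylsilyl)indole-3-carboxylate | COC(=O)c1cn(C)c2cc([Si](C)(C)C)c([Si](C)(C)C)cc12 | intermediate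
13 | chloromagnesium derivative of 12 at C2, LiCl complex (not isolated) | COC(=O)c1c([Mg]Cl)n(C)c2cc([Si](C)(C)C)c([Si](C)(C)C)cc12 | intermediate
14 | methyl 2-bromo-1-methyl-5,6-bis(trimethylsilyl)indole-3-carboxylate | COC(=O)c1c(Br)n(C)c2cc([Si](C)(C)C)c([Si](C)(C)C)cc12 | intermediate
15 | methyl 2,5-dibromo-1-methyl-6-(trimethylsilyl)indole-3-carboxylate (not isolated) | COC(=O)c1c(Br)n(C)c2cc([Si](C)(C)C)c(Br)cc12 | intermediate
16 | methyl 2,6-dibromo-1-methyl-5-(trimethylsilyl)indole-3-carboxylate (not isolated) | COC(=O)c1c(Br)n(C)c2cc(Br)c([Si](C)(C)C)cc12 | intermediate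
17 | methyl 2,5,6-tribromo-1-methylindole-3-carboxylate | COC(=O)c1c(Br)n(C)c2cc(Br)c(Br)cc12 | intermediate
18 | (2,5,6-tribromo-1-methylindol-3-yl)methanol | OCc1c(Br)n(C)c2cc(Br)c(Br)cc12 | intermediate
19 | (2,5,6-tribromo-1-methylindol-3-yl)methyl methanesulfonate (not isolated) | CS(=O)(=O)OCc1c(Br)n(C)c2cc(Br)c(Br)cc12 | intermediate
20 | 1-(2,5,6-tribromo-1-methylindol-3-yl)-N,N-dimethylmethanamine | CN(C)Cc1c(Br)n(C)c2cc(Br)c(Br)cc12 | intermediate
21 | 1-(2,5,6-tribromo-1-methylindol-3-yl)-N,N-dimethylmethanamine N-oxide | Cn1c(Br)c(C[N+](C)(C)[O-])c2cc(Br)c(Br)cc21 | target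

**Step count and risks**

Total step count: 11.
Longest linear sequence: 11 steps, from 1 and 2 to 21; 10 enters at step 6.

Steps most likely to fail:

1. Step 6. The hindered, weakly activated alkyne may add so slowly that thermal decomposition or self-reaction of the pyranone outruns cycloaddition. The fallback sets out from 9 and comes back at 17. Compound 9 would be heated in toluene at reflux together with phenyl vinyl sulfoxide, an electron-poor acetylene equivalent. Cycloaddition across C4 and C7, loss of CO2 and thermal syn-elimination of benzenesulfenic acid should give methyl 1-methylindole-3-carboxylate F1. Electrophilic dibromination by Br2 in AcOH, which an indole-3-carboxylate directs to C5 and C6, should give methyl 5,6-dibromo-1-methylindole-3-carboxylate F2. Magnesiation at C2 by TMPMgCl·LiCl in THF at low temperature should give the chloromagnesium derivative of the dibromo ester F3, and a quench by BrCl2CCCl2Br rejoins the route at 17.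

2. Step 5. The C7-unsubstituted pyranone may dimerise or be ring-opened by adventitious water while it is concentrated and isolated. The fallback sets out from 7 and comes back at 12. Acid 7 would be heated in a closed vessel together with Ac2O and a large excess of 10, so that the pyranone forms in the presence of the dienophile and is consumed as it forms, the way transient 2-benzopyran-3-ones are handled. This telescoped generation and trapping makes no new compound (F0).

3. Step 8. The second bromodesilylation may stall on the deactivated ring, or traces of HBr may cause protodesilylation, leaving mixtures that carry bromine, silicon or hydrogen at C5 and C6. The fallback sets out from 14 and comes back at 17. Both silyl groups would be removed on purpose by CF3CO2H at room temperature (protodesilylation) to give methyl 2-bromo-1-methylindole-3-carboxylate F4. Electrophilic C–H dibromination by Br2 in AcOH, directed to C5 and C6 by the 3-ester and with C2 already blocked, should then give 17.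

**Further compounds**

F1 | step 6 | methyl 1-methylindole-3-carboxylate | COC(=O)c1cn(C)c2ccccc12
F2 | step 6 | methyl 5,6-dibromo-1-methylindole-3-carboxylate | COC(=O)c1cn(C)c2cc(Br)c(Br)cc12
F3 | step 6 | chloromagnesium derivative of methyl 5,6-dibromo-1-methylindole-3-carboxylate at C2 | COC(=O)c1c([Mg]Cl)n(C)c2cc(Br)c(Br)cc12
F0 | step 5 | none | none
F4 | step 8 | methyl 2-bromo-1-methylindole-3-carboxylate | COC(=O)c1c(Br)n(C)c2ccccc12
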